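## The problem

Compound 18 is a daucane-type sesquiterpenoid ester. A cyclopentane (C1–C5; C1 = quaternary carbon bearing CH3, C4 = isopropyl carbinol, C5 = ring-fusion CH) is trans-fused through C1–C5 to a cyclohept-2-enone (C6 = acyloxy CH, C7 = CH2, C8(CH3)=C9, C10 = ketone next to C1). Four contiguous stereocentres must be set as one enantiomer, (1S,4R,5S,6S). The C1 methyl, the C4 hydroxyl and the C5–C6 bond lie on one face of the five-membered ring; H5, the isopropyl group and the C1–C10 bond lie on the other; the C6 oxygen is syn to H5 on the seven-membered ring. C1 is an all-carbon quaternary centre with no heteroatom beside it, so it has to come from a chiral catalyst. Once it stands, it can direct C5 (new bond trans to the larger C1 substituent), C5 can direct C4 (nucleophile anti to the C5 side chain), and C5 together with a defined enolate geometry can fix C6. Three groups limit the reagents: the tertiary C4 alcohol dehydrates in acid, the aryl ester does not survive organometallic reagents, and in the finished ring the C6 acyloxy group is β to C7, whose hydrogens are acidified through the enone, so base can expel the ester by vinylogous elimination. The seven-membered ring also holds a trisubstituted, electron-poor alkene beside a neopentyl-type ketone, which rules out closures that need a second carbonyl β to the C6 oxygen. The enabling feature is that C4, C5 and C1 are the carbonyl, α- and β-carbons of 3-methylcyclopent-2-en-1-one 7, with the methyl group already in place. The two bonds joining this ring to the rest of the seven-membered ring, C1–C10 and C5–C6, start from exactly that β/α pair, which is the pair a conjugate addition followed by aldol trapping creates.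

## Retrosynthesis

**C8=C9, 18 ⇒ 17.** The ring alkene is cut first, opening the seven-membered ring to the monocyclic vinyl ketone 17 with a methallyl arm. The neighbouring cuts are worse. Making the ester C–O bond last would expose an enone with acidified C7 hydrogens to amine base. An aldol closure of C8–C9 would need a C8 ketone β to the C6 oxygen and would compete with five-ring aldolisation of C7 onto C10. The precursor is a cyclopentane with two trans arms. The forward ring-closing metathesis must join an electron-poor vinyl group to a 1,1-disubstituted alkene, but it needs neither acid nor base.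

**C9=CH2, 17 ⇒ 15.** Removing the terminal methylene leads to methyl ketone 15. C1 is quaternary, so the ketone enolises only towards C9, and a Mannich methylenation (through amine 16) has no regiochemical choice. Building the enone from a C10 aldehyde or acid derivative would cost extra redox steps. Ketone 15 is storable where 17 is not. The forward step has to tolerate the ester, the tertiary alcohol and the alkene.

**Ester C–O, 15 ⇒ 13 + 14.** The aroyl group is taken off to give diol ketone 13 and acid chloride 14. Acylating before ring closure keeps base away from the final enone and removes a late protection/deprotection pair. The forward step only has to tell a secondary from a tertiary hydroxyl.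

**C10=O from C10–Si (and C6 O–Si), 13 ⇒ 11.** The acetyl group is traced to a 1-silylethenyl group. A trimethylsilyl group would have to be removed with acid and the resulting neopentyl vinyl group oxidised with divalent palladium, or be epoxidised with a peracid. The first endangers the C4 alcohol and the methallyl alkene. The second is slow and regiochemically unreliable beside a quaternary carbon. The third attacks the methallyl alkene first. A benzyldimethylsilyl group avoids all three problems. Fluoride unlocks it (silanol 12), a nucleophilic peroxide oxidation converts C–Si into C=O without touching isolated alkenes, and the same fluoride removes the C6 silyl ether. One operation thus replaces three.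

**C4–isopropyl, 11 ⇒ 10.** Cutting the isopropyl group gives cyclopentanone 10. No other C4 bond can be cut without losing the enone logic, and the ketone is what the key step leaves behind. The forward addition needs a non-basic branched nucleophile and attack on the H5 face.

**C6 O–Si, 10 ⇒ 9.** The triethylsilyl ether is removed to reveal aldol 9. The ether blocks retro-aldol cleavage and metal chelation in the addition step and adds bulk to the face that must stay closed.

**C1–C10 and C5–C6, 9 ⇒ 7 + 4 + 6.** Both bonds from the five-membered ring to the future seven-membered ring are cut at once, giving enone 7, alkenylalane 4 and aldehyde 6. A stepwise version fails on regiochemistry: a 3,3-disubstituted cyclopentanone is deprotonated at the open C3 side, not at C5, whereas the conjugate addition delivers enolate 8 exactly at C5. Three stereocentres and thirteen of the fifteen skeletal carbons fall back to three small achiral pieces. The forward reaction needs catalyst control at C1, trans induction at C5 and an anti-selective closed aldol transition state at C6.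

**Reagents, 4 ⇒ 3 ⇒ 1 + 2 and 6 ⇒ 5.** Alane 4 comes from hydroalumination of silylacetylene 3, itself made from chlorosilane 1 and Grignard reagent 2. Aldehyde 6 comes from oxidation of alcohol 5.

## Roads not taken

**Alternative 1:**
- **Cut and key step.** The five-membered ring is cut at C4–C5 and the seven-membered ring is the starting point. Prochiral triketone A1 would be desymmetrised by enantioselective reduction of one ring carbonyl (setting C1 and C10 together) and taken on to keto enol triflate A2. CrCl2 with catalytic NiCl2 would then turn the C5 triflate into an alkenylchromium nucleophile that closes onto the isopropyl ketone to give allylic alcohol A3 (intramolecular Nozaki–Hiyama–Kishi reaction).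
- **Merits.** The quaternary centre comes from a symmetric precursor. The C4 carbinol forms intramolecularly, which is better than the intermolecular addition of step 6. A later syn hydroboration of C5=C6 matches the H5/O6 relation of 18.
- **Weak points.** The three ketones of A1 must be told apart twice, in the reduction and in the triflation. Alkenylchromium additions are far less dependable with ketones than with aldehydes; here the ketone is α-branched and the nucleophilic carbon adjoins a quaternary centre. The hydroboration must attack an alkene flanked by two fully substituted carbons from the isopropyl face. A3 also has no C8 methyl and only bare methylenes at C7–C9, so the enone needs dehydrogenation, methyl conjugate addition and a second dehydrogenation.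
- **Comparison.** The chosen plan has the full skeleton and the final oxidation pattern at C6 and C10 after step 7.

**Alternative 2:**
- **Cut and key step.** The seven-membered ring is cut at C7–C8 and C1–C10 into the diene C1=C5–C6=C7 of vinylcyclopentene A4 and the three carbons of diazo ester A5. Rh2(S-DOSP)4 would cyclopropanate C6=C7, and a Cope rearrangement would deliver bicyclic diene ester A6.
- **Merits.** One catalytic step closes the medium ring and sets C1 stereospecifically. C4 is carried in from the start, so both the hindered ketone addition and the metathesis risk of the chosen plan disappear. In ring construction this road is superior.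
- **Weak points.** The Cope step must create a quaternary carbon from a tetrasubstituted ring alkene in a crowded boat transition state. The catalyst must cooperate with the resident C4 centre. A5 lacks a stabilising terminal substituent and is prone to electrocyclise. A6 is also at the wrong oxidation level in several places: CO2Me must become CH3, the neopentyl C10 methylene must be oxidised in competition with the doubly allylic C7, and C5=C6 must be hydrated anti-Markovnikov with trans-fusion control.
- **Comparison.** In the chosen plan every carbon arrives at or one step from its final oxidation state.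

**Alternative 3:**
- **Cut and key step.** Both rings are cut at once, at C1–C5 and C8–C9, back to the acyclic chloro ketone A7. NaOCH2CF3 in CF3CH2OH would ionise it across C9–C10–C1, and an intramolecular (4+3) cycloaddition with the (E,E)-diene would give hydroazulenone A8.
- **Merits.** No other plan gains so much complexity in one step. The C10 ketone is correctly placed, and the count of steps to the bicycle is the lowest.
- **Weak points.** Open-chain dienes populate the s-cis form poorly and are weak partners for such cations. The C9 terminus is unsubstituted, so solvent capture and Favorskii-type pathways compete. A single remote centre, C4, would have to control C1, C5 and the trans fusion. A7 itself needs an enantioselective route to an acyclic tertiary carbinol. From A8 the C6=C7 alkene must be oxygenated at C6 and not C7, with little to distinguish two secondary alkene carbons. The C8 stereocentre is made only to be destroyed by dehydrogenation.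
- **Comparison.** The chosen plan is longer to the bicycle, but each stereocentre has an identifiable control element and the C6 oxygen is built in by the aldol.

Key step: step 4

Assumption: L is the bidentate carbene 1-(2,6-diethylphenyl)-4,5-diphenyl-3-(2-sulfonatophenyl)imidazolidin-2-ylidene, used as its silver complex [AgL]2. Both antipodes derive from the enantiomers of 1,2-diphenylethane-1,2-diamine, and the one that gives (S)-configured C1 is used.

## Route

Step 1
Reactants: 1 benzylchlorodimethylsilane; 2 ethynylmagnesium bromide
Product: 3 benzyl(ethynyl)dimethylsilane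
Conditions: THF, 0 °C to rt; distillation
Reagents that add atoms: none
Why: Substitution at silicon by an alkynyl Grignard reagent. The benzyldimethylsilyl group should behave like trimethylsilyl in steps 2 and 4 but can later be unlocked by fluoride for C–Si oxidation.

Step 2
Reactants: 3 benzyl(ethynyl)dimethylsilane
Product: 4 [1-(benzyldimethylsilyl)ethenyl]diisobutylaluminium (kept as a stock solution)
Conditions: i-Bu2AlH (1.0 equiv), hexanes–THF, 55 °C
Reagents that add atoms: diisobutylaluminium hydride, CC(C)C[AlH]CC(C)C
Why: Hydroalumination of a silylacetylene: Al–H adds syn, and aluminium goes to the silicon-bearing carbon, where the C–Al bond is stabilised, giving the geminal Al/Si alkene. The ether co-solvent tempers the hydride and holds back deprotonation of the terminal alkyne.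

Step 3
Reactants: 5 3-methylbut-3-en-1-ol
Product: 6 3-methylbut-3-enal
Conditions: Dess–Martin periodinane, CH2Cl2, 0 °C to rt; cold aq. NaHCO3/Na2S2O3 wash, dried solution used the same day
Reagents that add atoms: none
Why: Dess–Martin oxidation needs neither amine base nor strong acid, the two agents that move the β,γ-alkene into conjugation. The volatile aldehyde is neither concentrated nor stored.

Step 4
Reactants: 7 3-methylcyclopent-2-en-1-one; 4 [1-(benzyldimethylsilyl)ethenyl]diisobutylaluminium; 6 3-methylbut-3-enal
Product: 9 (2S,3S)-3-[1-(benzyldimethylsilyl)ethenyl]-2-[(1S)-1-hydroxy-3-methylbut-3-en-1-yl]-3-methylcyclopentan-1-one, via aluminium enolate 8 (not isolated)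
Conditions: CuCl2·2H2O (5 mol %), [AgL]2 (2.5 mol %), 4 (1.3 equiv), THF, −30 °C; then 6 (2.5 equiv, CH2Cl2 solution), −78 °C; aq. potassium sodium tartrate
Reagents that add atoms: none
Why: The alane reduces CuCl2·2H2O to monovalent copper, the carbene moves from silver to copper, and Al-to-Cu exchange gives an alkenylcopper complex that transfers its sp2 ligand rather than isobutyl. π-Complexation of 7, oxidative addition at the β-carbon to a trivalent copper intermediate and reductive elimination form C1–C10; the closest known reaction type is the carbene–copper-catalysed enantioselective conjugate addition of silyl-substituted alkenylaluminium reagents to β-substituted cyclic enones, joined to the classical conjugate addition–aldol three-component sequence. C1 is set by the chiral carbene, whose sulfonate arm binds aluminium and fixes the enone face that is attacked. Enolate 8 forms regiospecifically at C5, a position that deprotonation of the saturated ketone would not reach. The aluminium of 8 binds aldehyde 6, and C5–C6 forms through a closed six-membered chair (Zimmerman–Traxler) transition state. C5 is set by C1: the aldehyde enters on the methyl face, away from the much larger silylalkenyl group, and the trans product is also the one favoured by equilibration at this epimerisable carbon. C6 is set by the enolate geometry: a ring enolate is necessarily E(O), and with the aldehyde chain equatorial the chair gives the anti aldol, which is the (5S,6S) relation of 18. No ring is closed; the step needs 1,4- over 1,2-addition, alkenyl over isobutyl transfer and addition over proton transfer from the acidic β,γ-unsaturated aldehyde, secured by the soft copper nucleophile, the faster migration of sp2 carbon and the low basicity of the aluminium enolate at −78 °C.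

Step 5
Reactants: 9 (2S,3S)-3-[1-(benzyldimethylsilyl)ethenyl]-2-[(1S)-1-hydroxy-3-methylbut-3-en-1-yl]-3-methylcyclopentan-1-one
Product: 10 (2S,3S)-3-[1-(benzyldimethylsilyl)ethenyl]-3-methyl-2-[(1S)-3-methyl-1-(triethylsilyloxy)but-3-en-1-yl]cyclopentan-1-one
Conditions: Et3SiOTf, 2,6-lutidine, CH2Cl2, −78 °C
Reagents that add atoms: triethylsilyl trifluoromethanesulfonate, CC[Si](CC)(CC)OS(=O)(=O)C(F)(F)F
Why: Silylation of a hindered secondary alcohol with a silyl triflate and a hindered pyridine base is fast at low temperature, so retro-aldol cleavage, dehydration and C5 epimerisation should be avoided. The ether prevents chelation in step 6, shields the lower face and is removed in step 7 without a step of its own.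

Step 6
Reactants: 10 (2S,3S)-3-[1-(benzyldimethylsilyl)ethenyl]-3-methyl-2-[(1S)-3-methyl-1-(triethylsilyloxy)but-3-en-1-yl]cyclopentan-1-one
Product: 11 (1R,2S,3S)-3-[1-(benzyldimethylsilyl)ethenyl]-3-methyl-2-[(1S)-3-methyl-1-(triethylsilyloxy)but-3-en-1-yl]-1-(propan-2-yl)cyclopentan-1-ol
Conditions: CeCl3 (anhydrous), i-PrMgCl, THF, −78 to 0 °C; aq. NH4Cl
Reagents that add atoms: isopropylmagnesium chloride, CC(C)[Mg]Cl
Why: Organocerium 1,2-addition: the low basicity of the reagent holds back enolisation, loss of the β-silyloxy group and β-hydride transfer. With the trans C5 and C1 arms both pseudo-equatorial, the lower face carries the C5 side chain and the pseudo-axial C1 methyl. Isopropyl should therefore enter on the H5 face and place the C4 hydroxyl cis to the C5–C6 bond (4R).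

Step 7
Reactants: 11 (1R,2S,3S)-3-[1-(benzyldimethylsilyl)ethenyl]-3-methyl-2-[(1S)-3-methyl-1-(triethylsilyloxy)but-3-en-1-yl]-1-(propan-2-yl)cyclopentan-1-ol
Product: 13 1-[(1S,2S,3R)-3-hydroxy-2-[(1S)-1-hydroxy-3-methylbut-3-en-1-yl]-1-methyl-3-(propan-2-yl)cyclopentyl]ethan-1-one, via silanol 12 (not isolated)
Conditions: Bu4NF (4 equiv), THF, 0 °C to rt; then KHCO3, 30 % aq. H2O2, MeOH, 40 °C
Reagents that add atoms: hydrogen peroxide, OO; water, O (silanol oxygen of 12 only)
Why: Tamao–Fleming oxidation of an alkenylsilane: fluoride cleaves the benzyl–silicon bond and the triethylsilyl ether, hydroperoxide adds to silicon, the alkenyl carbon migrates from Si to O, and the silyl enol ether hydrolyses to the methyl ketone. The oxidant is nucleophilic, so the methallyl alkene and the tertiary alcohol are left alone and no stereocentre is touched.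

Step 8
Reactants: 13 1-[(1S,2S,3R)-3-hydroxy-2-[(1S)-1-hydroxy-3-methylbut-3-en-1-yl]-1-methyl-3-(propan-2-yl)cyclopentyl]ethan-1-one; 14 3,4-dimethoxybenzoyl chloride
Product: 15 (1S)-1-[(1S,2S,5R)-2-acetyl-5-hydroxy-2-methyl-5-(propan-2-yl)cyclopentyl]-3-methylbut-3-en-1-yl 3,4-dimethoxybenzoate
Conditions: 14 (1.3 equiv), Et3N, DMAP (20 mol %), CH2Cl2, 0 °C to rt
Reagents that add atoms: none
Why: DMAP-catalysed acylation takes the secondary C6 hydroxyl and leaves the tertiary C4 hydroxyl, with retention at C6. At this stage no enolisable position lies β to the new ester, so the amine base is harmless.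

Step 9
Reactants: 15 (1S)-1-[(1S,2S,5R)-2-acetyl-5-hydroxy-2-methyl-5-(propan-2-yl)cyclopentyl]-3-methylbut-3-en-1-yl 3,4-dimethoxybenzoate
Product: 17 (1S)-1-[(1S,2S,5R)-5-hydroxy-2-methyl-5-(propan-2-yl)-2-(prop-2-enoyl)cyclopentyl]-3-methylbut-3-en-1-yl 3,4-dimethoxybenzoate, via Mannich base 16 (not isolated)
Conditions: (CH2O)n, i-Pr2NH·CF3CO2H (1 equiv), CF3CO2H (10 mol %), THF, 65 °C
Reagents that add atoms: paraformaldehyde (as formaldehyde), C=O; diisopropylammonium trifluoroacetate, CC(C)[NH2+]C(C)C.[O-]C(=O)C(F)(F)F (its amine stays in 16 only)
Why: Mannich α-methylenation: the ketone can enolise only towards C9, the enol adds to the iminium ion, and the bulky amine is lost from 16 in the flask. The buffered ammonium salt is too weak an acid to ionise the C4 alcohol or cleave the ester.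

Step 10
Reactants: 17 (1S)-1-[(1S,2S,5R)-5-hydroxy-2-methyl-5-(propan-2-yl)-2-(prop-2-enoyl)cyclopentyl]-3-methylbut-3-en-1-yl 3,4-dimethoxybenzoate
Product: 18 (3R,3aS,4S,8aS)-3-hydroxy-6,8a-dimethyl-8-oxo-3-(propan-2-yl)-1,2,3,3a,4,5,8,8a-octahydroazulen-4-yl 3,4-dimethoxybenzoate
Conditions: second-generation Grubbs catalyst (10 mol %), toluene (2 mM), 80 °C, argon sparge
Reagents that add atoms: none
Why: Ring-closing metathesis of a vinyl ketone with a 1,1-disubstituted alkene is an established route to β-methyl cycloalkenones, hydroazulenones included; it forms C8=C9 with loss of ethene, and the ring size enforces the Z alkene. The trans arms on C1 and C5 lead to the unstrained trans-fused bicycle. No stereocentre is touched, and the neutral medium spares the ester, the tertiary alcohol and the base-sensitive C6/C7 array.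

## Compound list

1 | benzylchlorodimethylsilane | C[Si](C)(Cl)Cc1ccccc1 | starting material
2 | ethynylmagnesium bromide | C#C[Mg]Br | starting material
3 | benzyl(ethynyl)dimethylsilane | C#C[Si](C)(C)Cc1ccccc1 | intermediate
4 | [1-(benzyldimethylsilyl)ethenyl]diisobutylaluminium | C=C([Si](C)(C)Cc1ccccc1)[Al](CC(C)C)CC(C)C | intermediate
5 | 3-methylbut-3-en-1-ol | CC(=C)CCO | starting material
6 | 3-methylbut-3-enal | CC(=C)CC=O | intermediate
7 | 3-methylcyclopent-2-en-1-one | CC1=CC(=O)CC1 | starting material
8 | diisobutylaluminium (3S)-3-[1-(benzyldimethylsilyl)ethenyl]-3-methylcyclopent-1-en-1-olate | C=C([Si](C)(C)Cc1ccccc1)[C@@]2(C)CCC(O[Al](CC(C)C)CC(C)C)=C2 | intermediate (not isolated)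
9 | (2S,3S)-3-[1-(benzyldimethylsilyl)ethenyl]-2-[(1S)-1-hydroxy-3-methylbut-3-en-1-yl]-3-methylcyclopentan-1-one | O=C1CC[C@](C)(C(=C)[Si](C)(C)Cc2ccccc2)[C@H]1[C@@H](O)CC(C)=C | intermediate
10 | (2S,3S)-3-[1-(benzyldimethylsilyl)ethenyl]-3-methyl-2-[(1S)-3-methyl-1-(triethylsilyloxy)but-3-en-1-yl]cyclopentan-1-one | O=C1CC[C@](C)(C(=C)[Si](C)(C)Cc2ccccc2)[C@H]1[C@@H](O[Si](CC)(CC)CC)CC(C)=C | intermediate
11 | (1R,2S,3S)-3-[1-(benzyldimethylsilyl)ethenyl]-3-methyl-2-[(1S)-3-methyl-1-(triethylsilyloxy)but-3-en-1-yl]-1-(propan-2-yl)cyclopentan-1-ol | O[C@@]1(C(C)C)CC[C@](C)(C(=C)[Si](C)(C)Cc2ccccc2)[C@H]1[C@@H](O[Si](CC)(CC)CC)CC(C)=C | intermediate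
12 | (1R,2S,3S)-3-[1-(hydroxydimethylsilyl)ethenyl]-2-[(1S)-1-hydroxy-3-methylbut-3-en-1-yl]-3-methyl-1-(propan-2-yl)cyclopentan-1-ol | O[C@@]1(C(C)C)CC[C@](C)(C(=C)[Si](C)(C)O)[C@H]1[C@@H](O)CC(C)=C | intermediate (not isolated)
13 | 1-[(1S,2S,3R)-3-hydroxy-2-[(1S)-1-hydroxy-3-methylbut-3-en-1-yl]-1-methyl-3-(propan-2-yl)cyclopentyl]ethan-1-one | O[C@@]1(C(C)C)CC[C@](C)(C(C)=O)[C@H]1[C@@H](O)CC(C)=C | intermediate
14 | 3,4-dimethoxybenzoyl chloride | COc1ccc(C(=O)Cl)cc1OC | starting material
15 | (1S)-1-[(1S,2S,5R)-2-acetyl-5-hydroxy-2-methyl-5-(propan-2-yl)cyclopentyl]-3-methylbut-3-en-1-yl 3,4-dimethoxybenzoate | O[C@@]1(C(C)C)CC[C@](C)(C(C)=O)[C@H]1[C@@H](OC(=O)c2ccc(OC)c(OC)c2)CC(C)=C | intermediate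
16 | (1S)-1-[(1S,2S,5R)-2-[3-(diisopropylamino)propanoyl]-5-hydroxy-2-methyl-5-(propan-2-yl)cyclopentyl]-3-methylbut-3-en-1-yl 3,4-dimethoxybenzoate | O[C@@]1(C(C)C)CC[C@](C)(C(=O)CCN(C(C)C)C(C)C)[C@H]1[C@@H](OC(=O)c2ccc(OC)c(OC)c2)CC(C)=C | intermediate (not isolated)
17 | (1S)-1-[(1S,2S,5R)-5-hydroxy-2-methyl-5-(propan-2-yl)-2-(prop-2-enoyl)cyclopentyl]-3-methylbut-3-en-1-yl 3,4-dimethoxybenzoate | O[C@@]1(C(C)C)CC[C@](C)(C(=O)C=C)[C@H]1[C@@H](OC(=O)c2ccc(OC)c(OC)c2)CC(C)=C | intermediate
18 | (3R,3aS,4S,8aS)-3-hydroxy-6,8a-dimethyl-8-oxo-3-(propan-2-yl)-1,2,3,3a,4,5,8,8a-octahydroazulen-4-yl 3,4-dimethoxybenzoate | COc1ccc(C(=O)O[C@H]2CC(C)=CC(=O)[C@@]3(C)CC[C@@](O)(C(C)C)[C@H]23)cc1OC | target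

## Step count and least certain steps

Total: 10 steps. Longest linear sequence: 9 steps (1, 2, 4, 5, 6, 7, 8, 9, 10). Step 3 is a one-step side branch.

**Step 4 (key step).**
- **Risk.** Aluminium enolates are sluggish nucleophiles. The aldehyde may therefore be consumed by surplus alane (alkenyl or hydride transfer), be deprotonated, or drift into conjugation before the aldol takes place. Five-membered-ring enolates also give rather loose chair transition states, so simple diastereoselection at C6 may be modest.
- **Fallback.** The tandem is split. Setting out from enolate 8, Me3SiOTf traps it as the trimethylsilyl enol ether F1, which is freed from aluminium and copper residues. MeLi in THF then releases the lithium enolate F2 with the double bond still at C4=C5, and aldehyde 6 is added at −78 °C, returning to the route at 9.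

**Step 6.**
- **Risk.** The hindered ketone may enolise and then expel the C6 silyloxy group. β-Hydride transfer from the branched nucleophile would give reduction instead of addition. Facial selectivity would erode if the ring populates the conformer with the silylalkenyl group pseudo-axial.
- **Fallback.** A flat sp2 nucleophile without β-hydrogen replaces isopropyl, and saturation is postponed to the end. From 10, isopropenylmagnesium bromide with CeCl3 gives the isopropenyl carbinol F3. The conditions of steps 7–10 then carry it through the silanol F4 (in the flask), the diol ketone F5, the veratrate F6, the Mannich base F7 (in the flask) and the vinyl ketone F8 to the bicyclic dienone F9. The isopropenyl group sits on a fully substituted carbon and should be too hindered to enter metathesis. H2 with RhCl(PPh3)3 then saturates the 1,1-disubstituted alkene and leaves the trisubstituted enone, returning at 18.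

**Step 7.**
- **Risk.** Silicon sits next to a quaternary carbon, so peroxide attack may be slow and fluoride-induced cleavage of the alkenyl–silicon bond (protodesilylation) may overtake the oxidation.
- **Fallback.** That cleavage is made the intended reaction. From 11, Bu4NF with CuI in THF (through silanol 12) gives the vinyl diol F10 under non-acidic conditions. Acylation with 14 as in step 8 gives the vinyl veratrate F11. A Tsuji–Wacker oxidation (PdCl2, CuCl, O2, DMF–H2O), which prefers the monosubstituted alkene over the 1,1-disubstituted one, returns to the route at 15.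

**Step 9.**
- **Risk.** The Mannich reaction at a neopentyl-type ketone may be slow, leaving time for formaldehyde to engage the methallyl alkene in an ene or Prins process. The unsubstituted vinyl ketone may polymerise or re-add amine on prolonged heating.
- **Fallback.** A sturdier metathesis partner is made by aldol condensation. From 15, Bu2BOTf and i-Pr2NEt give the boron enolate F12. Acetaldehyde at −78 °C gives the β-hydroxy ketone F13 (epimers at the new carbinol). MsCl/Et3N gives the mesylate F14, which loses methanesulfonate with DBU to give the (E)-propenyl ketone F15. Under the conditions of step 10 this closes with loss of propene, returning at 18.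

**Step 10.**
- **Risk.** Both alkenes are reluctant. The catalyst loads slowly on the 1,1-disubstituted terminus, and an acyl-substituted ruthenium carbene decays readily. Intermolecular coupling, catalyst death and alkene migration may therefore outrun closure of the trans-fused seven-membered ring.
- **Fallback.** The electron-poor partner is switched off temporarily. From 17, Luche reduction (NaBH4, CeCl3·7H2O, MeOH, −78 °C) gives the dienol F16 (C10 epimers), whose allylic alcohol is a much better metathesis partner. Ring closure with the second-generation Grubbs catalyst gives the bicyclic allylic alcohol F17, and MnO2 reoxidises C10, returning at 18.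

## Further compounds

F1 | step 4 | {[(3S)-3-[1-(benzyldimethylsilyl)ethenyl]-3-methylcyclopent-1-en-1-yl]oxy}trimethylsilane | C=C([Si](C)(C)Cc1ccccc1)[C@@]2(C)CCC(O[Si](C)(C)C)=C2
F2 | step 4 | lithium (3S)-3-[1-(benzyldimethylsilyl)ethenyl]-3-methylcyclopent-1-en-1-olate | C=C([Si](C)(C)Cc1ccccc1)[C@@]2(C)CCC(O[Li])=C2
F3 | step 6 | isopropenyl analogue of 11 (prop-1-en-2-yl at C4) | O[C@@]1(C(C)=C)CC[C@](C)(C(=C)[Si](C)(C)Cc2ccccc2)[C@H]1[C@@H](O[Si](CC)(CC)CC)CC(C)=C
F4 | step 6 | isopropenyl analogue of silanol 12 | O[C@@]1(C(C)=C)CC[C@](C)(C(=C)[Si](C)(C)O)[C@H]1[C@@H](O)CC(C)=C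
F5 | step 6 | isopropenyl analogue of diol ketone 13 | O[C@@]1(C(C)=C)CC[C@](C)(C(C)=O)[C@H]1[C@@H](O)CC(C)=C
F6 | step 6 | isopropenyl analogue of ester 15 | O[C@@]1(C(C)=C)CC[C@](C)(C(C)=O)[C@H]1[C@@H](OC(=O)c2ccc(OC)c(OC)c2)CC(C)=C
F7 | step 6 | isopropenyl analogue of Mannich base 16 | O[C@@]1(C(C)=C)CC[C@](C)(C(=O)CCN(C(C)C)C(C)C)[C@H]1[C@@H](OC(=O)c2ccc(OC)c(OC)c2)CC(C)=C
F8 | step 6 | isopropenyl analogue of vinyl ketone 17 | O[C@@]1(C(C)=C)CC[C@](C)(C(=O)C=C)[C@H]1[C@@H](OC(=O)c2ccc(OC)c(OC)c2)CC(C)=C
F9 | step 6 | isopropenyl analogue of 18 (bicyclic dienone) | COc1ccc(C(=O)O[C@H]2CC(C)=CC(=O)[C@@]3(C)CC[C@@](O)(C(C)=C)[C@H]23)cc1OC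
F10 | step 7 | vinyl diol (ethenyl at C1 in place of acetyl of 13) | O[C@@]1(C(C)C)CC[C@](C)(C=C)[C@H]1[C@@H](O)CC(C)=C
F11 | step 7 | vinyl veratrate (ethenyl at C1 in place of acetyl of 15) | O[C@@]1(C(C)C)CC[C@](C)(C=C)[C@H]1[C@@H](OC(=O)c2ccc(OC)c(OC)c2)CC(C)=C
F12 | step 9 | dibutylboron enolate of 15 | O[C@@]1(C(C)C)CC[C@](C)(C(=C)OB(CCCC)CCCC)[C@H]1[C@@H](OC(=O)c2ccc(OC)c(OC)c2)CC(C)=C
F13 | step 9 | 3-hydroxybutanoyl analogue of 15 (epimers at the new carbinol) | O[C@@]1(C(C)C)CC[C@](C)(C(=O)CC(C)O)[C@H]1[C@@H](OC(=O)c2ccc(OC)c(OC)c2)CC(C)=C
F14 | step 9 | mesylate of F13 | O[C@@]1(C(C)C)CC[C@](C)(C(=O)CC(C)OS(C)(=O)=O)[C@H]1[C@@H](OC(=O)c2ccc(OC)c(OC)c2)CC(C)=C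
F15 | step 9 | (E)-but-2-enoyl analogue of 17 | O[C@@]1(C(C)C)CC[C@](C)(C(=O)/C=C/C)[C@H]1[C@@H](OC(=O)c2ccc(OC)c(OC)c2)CC(C)=C
F16 | step 10 | dienol from 1,2-reduction of 17 (C10 epimers) | O[C@@]1(C(C)C)CC[C@](C)(C(O)C=C)[C@H]1[C@@H](OC(=O)c2ccc(OC)c(OC)c2)CC(C)=C
F17 | step 10 | bicyclic C10 allylic alcohol (C10 epimers) | COc1ccc(C(=O)O[C@H]2CC(C)=CC(O)[C@@]3(C)CC[C@@](O)(C(C)C)[C@H]23)cc1OC
A1 | alternative 1 | 2-methyl-2-(4-methyl-3-oxopentyl)cycloheptane-1,3-dione | CC(C)C(=O)CCC1(C)C(=O)CCCCC1=O
A2 | alternative 1 | keto enol triflate (C5 triflate, C10 silyl ether, side-chain isopropyl ketone) | CC(C)C(=O)CC[C@@]1(C)C(OS(=O)(=O)C(F)(F)F)=CCCC[C@@H]1O[Si](C)(C)C(C)(C)C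
A3 | alternative 1 | bicyclic allylic tertiary alcohol with C5=C6 alkene and C10 silyl ether | CC(C)[C@]1(O)CC[C@@]2(C)C1=CCCC[C@@H]2O[Si](C)(C)C(C)(C)C
A4 | alternative 2 | 1-ethenyl-2-methyl-5-(propan-2-yl)-5-(triethylsilyloxy)cyclopent-1-ene | C=CC1=C(C)CC[C@@]1(O[Si](CC)(CC)CC)C(C)C
A5 | alternative 2 | methyl 2-diazobut-3-enoate | COC(=O)C(=[N+]=[N-])C=C
A6 | alternative 2 | bicyclic 5,8-diene ester with CO2Me on C8 | COC(=O)C1=CC[C@@]2(C)CC[C@@](O[Si](CC)(CC)CC)(C(C)C)C2=CC1
A7 | alternative 3 | acyclic tertiary α-chloro ketone with tethered (E,E)-diene (epimers at C–Cl) | CC(=O)C(C)(Cl)CC[C@@](O[Si](CC)(CC)CC)(C(C)C)/C=C/C=C/C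
A8 | alternative 3 | trans-fused 4-triethylsilyloxy hydroazulen-10-one with C6=C7 alkene and C8 methyl | O=C1C[C@@H](C)C=C[C@H]2[C@](O[Si](CC)(CC)CC)(C(C)C)CC[C@]12C
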